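Cuts: the two O7–Si bonds; then C4a–C5 and C8–C8a in each ring A (four C–C bonds); then the two C4a–S bonds of the activating groups; then C3–C3''; last C2–C3 and O1–C8a of each ring C.
Forward: each ring C arises by hetero-Diels–Alder reaction of 4-methoxybenzaldehyde. Two rings C are joined at C3–C3'' by oxidative enolate coupling, C4a is armed with a phenylsulfinyl group, both rings A are annulated last by Diels–Alder reaction and aromatisation, and the silyl groups are removed.
Enabling feature: rings A (C4a, C5, C6, C7, C8, C8a) hold no stereocentre. Their C4a=C8a edge already exists in each ring C as the push–pull alkene O1–C8a=C4a–C4=O, and C2, C3, C2'' and C3'' all lie in rings C.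
Stereochemistry: C2 and C2'' (S) come from a chiral titanium catalyst. C3 and C3'' (R) come from coupling anti to the C2 aryl groups (2,3-trans), so two (S)-units give the C2-symmetric isomer. All later steps are neutral or weakly acidic.

Key step: step 7

Assumption: the (S)-H8-BINOL/Ti(OiPr)4 catalyst is taken to direct attack to the Si face of aromatic aldehydes, as BINOL–titanium catalysts do in related carbonyl additions, which gives the (S)-pyranone; if the sense is opposite, the (R)-ligand is used.
Numbering: positions are discussed in flavanone numbering (pyranone C5 = C4a, pyranone C6 = C8a); the compound names of the bipyrans use pyran numbering.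

Step 1
Reactants: 1 4-methoxybenzaldehyde; 2 (E)-1-methoxy-3-(trimethylsilyloxy)buta-1,3-diene
Product: 4 (S)-2-(4-methoxyphenyl)-2,3-dihydro-4H-pyran-4-one, via aldol silyl ether 3 (not isolated)
Conditions: (S)-H8-BINOL (22 mol %), Ti(OiPr)4 (20 mol %), 4 Å MS, toluene, 0 °C; then TFA, CH2Cl2, 0 °C
Reagents that add atoms: none
Why: Catalytic asymmetric hetero-Diels–Alder reaction in its stepwise Mukaiyama aldol/cyclisation form, in which the chiral titanium binaphtholate shields one face of the bound aldehyde so that C2–C3 bond formation sets C2 as S, and TFA then closes ring C by oxa-Michael addition and loss of the methoxy group.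

Step 2
Reactants: 4 (S)-2-(4-methoxyphenyl)-2,3-dihydro-4H-pyran-4-one (two molecules)
Product: 6 (2S,2'S,3R,3'R)-2,2'-bis(4-methoxyphenyl)-2,2',3,3'-tetrahydro-4H,4'H-[3,3'-bipyran]-4,4'-dione, via lithium enolate 5 (not isolated)
Conditions: LDA (1.05 equiv), THF, −78 °C; FeCl3 (1.1 equiv), DMF, −78 °C → rt
Reagents that add atoms: none
Why: Oxidative homocoupling of a ketone lithium enolate, known for the α'-enolates of 5-substituted cyclohexenones, in which kinetic deprotonation at C3, one-electron oxidation and C–C bond formation on the face of each ring opposite the C2 aryl group set C3 and C3' trans to C2 and C2', so that two (S)-units give the (2S,3R,2'S,3'R) isomer, while the heterochiral dimer from residual (R)-4 is a separable diastereomer and its removal should raise the enantiopurity of 6.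

Step 3
Reactants: 6 (2S,2'S,3R,3'R)-2,2'-bis(4-methoxyphenyl)-2,2',3,3'-tetrahydro-4H,4'H-[3,3'-bipyran]-4,4'-dione
Product: 7 (2S,2'S,3R,3'R)-2,2'-bis(4-methoxyphenyl)-5,5'-bis(phenylsulfanyl)-2,2',3,3'-tetrahydro-4H,4'H-[3,3'-bipyran]-4,4'-dione
Conditions: PhSCl (2.3 equiv), pyridine (5 equiv), CH2Cl2, −20 °C → rt
Reagents that add atoms: benzenesulfenyl chloride, ClSc1ccccc1
Why: Electrophilic substitution at C4a, the nucleophilic α-carbon of the vinylogous ester, in which PhSCl attacks the enol ether to give an O1-stabilised cation and pyridine removes the acidic proton, the same addition–elimination course by which such pyranones are halogenated, with no stereocentre involved.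

Step 4
Reactants: 7 (2S,2'S,3R,3'R)-2,2'-bis(4-methoxyphenyl)-5,5'-bis(phenylsulfanyl)-2,2',3,3'-tetrahydro-4H,4'H-[3,3'-bipyran]-4,4'-dione
Product: 8 (2S,2'S,3R,3'R)-2,2'-bis(4-methoxyphenyl)-5,5'-bis(phenylsulfinyl)-2,2',3,3'-tetrahydro-4H,4'H-[3,3'-bipyran]-4,4'-dione (mixture of sulfur epimers)
Conditions: mCPBA (2.0 equiv), CH2Cl2, −78 → −40 °C
Reagents that add atoms: 3-chloroperbenzoic acid, OOC(=O)c1cccc(Cl)c1
Why: Chemoselective sulfide-to-sulfoxide oxidation with one equivalent of peracid per sulfur, sulfur being far more nucleophilic than the acceptor-substituted enol ether or the anisyl rings; sulfinyl is chosen because it lowers the LUMO of C8a=C4a and can later leave by syn elimination, so its configuration does not matter.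

Step 5
Reactants: 9 1,1-dimethoxyethene (2.2 equiv); 10 acetyl chloride
Product: 11 4,4-dimethoxybut-3-en-2-one
Conditions: Et2O, 0 °C → rt
Reagents that add atoms: none
Why: C-acylation of a ketene acetal by an acid chloride, a classical route to acylketene acetals, in which the second equivalent of 9 traps the HCl and collapses to methyl acetate and chloromethane.

Step 6
Reactants: 11 4,4-dimethoxybut-3-en-2-one
Product: 12 tert-butyl[(4,4-dimethoxybuta-1,3-dien-2-yl)oxy]dimethylsilane
Conditions: TBSOTf (1.1 equiv), Et3N (1.5 equiv), Et2O, 0 °C → rt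
Reagents that add atoms: tert-butyldimethylsilyl triflate, CC(C)(C)[Si](C)(C)OS(=O)(=O)C(F)(F)F
Why: Soft enolisation and O-silylation of a methyl ketone with a silyl triflate and an amine, the standard route to 2-silyloxybutadienes, with only the CH3 group open to deprotonation and with the TBS group chosen so that the later aryl silyl ether survives methanol and chromatography.

Step 7
Reactants: 8 (2S,2'S,3R,3'R)-2,2'-bis(4-methoxyphenyl)-5,5'-bis(phenylsulfinyl)-2,2',3,3'-tetrahydro-4H,4'H-[3,3'-bipyran]-4,4'-dione; 12 tert-butyl[(4,4-dimethoxybuta-1,3-dien-2-yl)oxy]dimethylsilane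
Product: 15 (2S,3R,2''S,3''R)-7,7''-bis(tert-butyldimethylsilyloxy)-5,5''-dimethoxy-2,2''-bis(4-methoxyphenyl)-[3,3''-bichromane]-4,4''-dione, via twofold cycloadduct 13 (not isolated), via bis-ketal cyclohexadiene 14 (not isolated)
Conditions: 12 (6 equiv), 4 Å MS, toluene, 100 °C, sealed tube
Reagents that add atoms: none
Why: Proposed new method: in each ring C the alkene C8a=C4a is pushed by O1 and pulled by both C4=O and the sulfinyl group, so the methylene terminus of the electron-rich diene 12 should bond to C8a and its acetal carbon to C4a in a normal-electron-demand, strongly asynchronous [4+2] cycloaddition, each ring A closing intermolecularly with both σ-bonds (C8–C8a leading, C4a–C5 following) made in one event. The suprafacial addition places the sulfinyl group at C4a and H-8a cis in 13, the geometry needed for thermal syn elimination of PhSOH, which finds no other β-hydrogen and restores C4a=C8a to give 14. Ionisation of one C5 methoxy group of 14 gives a cation stabilised by O1, the remaining C5 oxygen and the C7 silyloxy group, and loss of H-8 aromatises the ring with OMe fixed at C5 and OTBS at C7. The closest known reaction types are the tandem Diels–Alder/sulfoxide pyrolysis of 2-sulfinylquinones and 2-sulfinylcycloalkenones and the regiocontrolled resorcinol synthesis from 1,1-dimethoxy-3-silyloxybutadienes with acetylenic ketones, haloquinones and 3-acceptor-substituted chromones, whereas a dihydropyranone has not served as the two-carbon partner. The only new stereocentres (C4a and C8a of 13) are transient and vanish on aromatisation, so facial selectivity and sulfur configuration are irrelevant. The step needs regioselectivity, which the polarisation just described secures, and integrity of C2, C3, C2'' and C3'', which the neutral, base-free medium secures because it triggers neither enolisation at C3 nor retro-oxa-Michael opening at O1–C2.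

Step 8
Reactants: 15 (2S,3R,2''S,3''R)-7,7''-bis(tert-butyldimethylsilyloxy)-5,5''-dimethoxy-2,2''-bis(4-methoxyphenyl)-[3,3''-bichromane]-4,4''-dione
Product: 16 4',4''',5,5''-tetramethylchamaejasmin, (2S,3R,2''S,3''R)
Conditions: HF·pyridine, THF/pyridine, 0 °C → rt
Reagents that add atoms: none
Why: Fluoride-induced cleavage of aryl silyl ethers in a weakly acidic, buffered medium in which the flavanone rings neither enolise at C3 nor open at O1–C2, so all four stereocentres should persist.

Compound list
1 | 4-methoxybenzaldehyde | COc1ccc(C=O)cc1 | starting material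
2 | (E)-1-methoxy-3-(trimethylsilyloxy)buta-1,3-diene | CO/C=C/C(=C)O[Si](C)(C)C | starting material
3 | (1E,5S)-1-methoxy-5-(4-methoxyphenyl)-5-(trimethylsilyloxy)pent-1-en-3-one | COc1ccc([C@@H](O[Si](C)(C)C)CC(=O)/C=C/OC)cc1 | intermediate (not isolated)
4 | (S)-2-(4-methoxyphenyl)-2,3-dihydro-4H-pyran-4-one | COc1ccc([C@H]2OC=CC(=O)C2)cc1 | intermediate
5 | lithium (S)-2-(4-methoxyphenyl)-2H-pyran-4-olate | COc1ccc([C@H]2OC=CC([O-])=C2)cc1.[Li+] | intermediate (not isolated)
6 | (2S,2'S,3R,3'R)-2,2'-bis(4-methoxyphenyl)-2,2',3,3'-tetrahydro-4H,4'H-[3,3'-bipyran]-4,4'-dione | COc1ccc([C@H]2OC=CC(=O)[C@@H]2[C@H]2C(=O)C=CO[C@@H]2c2ccc(OC)cc2)cc1 | intermediate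
7 | 5,5'-bis(phenylsulfanyl) derivative of 6, (2S,2'S,3R,3'R) | COc1ccc([C@H]2OC=C(Sc3ccccc3)C(=O)[C@@H]2[C@H]2C(=O)C(Sc3ccccc3)=CO[C@@H]2c2ccc(OC)cc2)cc1 | intermediate
8 | 5,5'-bis(phenylsulfinyl) derivative of 6, (2S,2'S,3R,3'R), sulfur centres as a mixture | COc1ccc([C@H]2OC=C(S(=O)c3ccccc3)C(=O)[C@@H]2[C@H]2C(=O)C(S(=O)c3ccccc3)=CO[C@@H]2c2ccc(OC)cc2)cc1 | intermediate
9 | 1,1-dimethoxyethene | COC(=C)OC | starting material
10 | acetyl chloride | CC(=O)Cl | starting material
11 | 4,4-dimethoxybut-3-en-2-one | COC(OC)=CC(C)=O | intermediate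
12 | tert-butyl[(4,4-dimethoxybuta-1,3-dien-2-yl)oxy]dimethylsilane | COC(OC)=CC(=C)O[Si](C)(C)C(C)(C)C | intermediate
13 | twofold cycloadduct: each ring C cis-fused at C4a/C8a to a 5,5-dimethoxy-7-(TBS-oxy)cyclohex-6-ene, PhS(O) at C4a cis to H-8a; C2, C3, C2'', C3'' as in 8; transient centres as a mixture | COc1ccc([C@H]2OC3CC(O[Si](C)(C)C(C)(C)C)=CC(OC)(OC)C3(S(=O)c4ccccc4)C(=O)[C@@H]2[C@H]2C(=O)C3(S(=O)c4ccccc4)C(CC(O[Si](C)(C)C(C)(C)C)=CC3(OC)OC)O[C@@H]2c2ccc(OC)cc2)cc1 | intermediate (not isolated)
14 | bis(5,5-dimethoxy-5,8-dihydro) form of 15 (C4a=C8a and C6=C7 in each ring A) | COc1ccc([C@H]2OC3=C(C(OC)(OC)C=C(O[Si](C)(C)C(C)(C)C)C3)C(=O)[C@@H]2[C@H]2C(=O)C3=C(CC(O[Si](C)(C)C(C)(C)C)=CC3(OC)OC)O[C@@H]2c2ccc(OC)cc2)cc1 | intermediate (not isolated)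
15 | (2S,3R,2''S,3''R)-7,7''-bis(tert-butyldimethylsilyloxy)-5,5''-dimethoxy-2,2''-bis(4-methoxyphenyl)-[3,3''-bichromane]-4,4''-dione | COc1ccc([C@H]2Oc3cc(O[Si](C)(C)C(C)(C)C)cc(OC)c3C(=O)[C@@H]2[C@H]2C(=O)c3c(OC)cc(O[Si](C)(C)C(C)(C)C)cc3O[C@@H]2c2ccc(OC)cc2)cc1 | intermediate
16 | 4',4''',5,5''-tetramethylchamaejasmin, (2S,3R,2''S,3''R) | COc1ccc([C@H]2Oc3cc(O)cc(OC)c3C(=O)[C@@H]2[C@H]2C(=O)c3c(OC)cc(O)cc3O[C@@H]2c2ccc(OC)cc2)cc1 | target

Total step count: 8. Longest linear sequence: 6 (steps 1, 2, 3, 4, 7, 8).

Steps most likely to fail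

1. Step 7.
- What may go wrong: the cycloaddition onto the push–pull alkene may be slower than the thermal decay of 12. Silyl transfer from 12 to the sulfoxide oxygen may divert 8 into Pummerer-type chemistry. The sulfenic acid released may sulfenylate the electron-rich new rings.
- Fallback (known chemistry; sets out from 1, comes back at 16): rings A are taken from a ready-made phloroglucinol and rings C are closed last. Commercial 1-(2,4-dihydroxy-6-methoxyphenyl)ethanone is protected with MOMCl and NaH to give 1-[2-methoxy-4,6-bis(methoxymethoxy)phenyl]ethanone F1. Oxidative coupling of its lithium enolate (LDA, then CuCl2) gives 1,4-bis[2-methoxy-4,6-bis(methoxymethoxy)phenyl]butane-1,4-dione F2. Twofold Claisen–Schmidt condensation of F2 with 1 (KOH, EtOH) gives (2E,3E)-2,3-bis(4-methoxybenzylidene)-1,4-bis[2-methoxy-4,6-bis(methoxymethoxy)phenyl]butane-1,4-dione F3. Methanolic HCl strips the four MOM groups and the freed ortho-phenols add to the enones (oxa-Michael). NaOAc in EtOH then equilibrates the mixture toward the racemic trans,trans-biflavanone F4. Removal of the diastereomers and preparative HPLC on a chiral stationary phase gives 16.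

2. Step 2.
- What may go wrong: the enolate may open by β-elimination of the ring oxygen (or electrocyclic opening of the 2H-pyranolate). It may be chlorinated instead of coupled. The coupling may show weak trans,trans selectivity.
- Fallback (sets out from 1, comes back at 6): the C3–C3' bond is bought with a succinyl unit instead of being made. Friedel–Crafts acylation of bis(trimethylsilyl)acetylene with succinyl chloride (AlCl3, CH2Cl2) gives 1,8-bis(trimethylsilyl)octa-1,7-diyne-3,6-dione F5. Methanol with catalytic DABCO desilylates it and adds in conjugate fashion to give (1E,7E)-1,8-dimethoxyocta-1,7-diene-3,6-dione F6. TBSOTf and Et3N then give (1E,3Z,5Z,7E)-3,6-bis(tert-butyldimethylsilyloxy)-1,8-dimethoxyocta-1,3,5,7-tetraene F7. F7 undergoes a twofold trans-selective catalytic asymmetric hetero-Diels–Alder reaction with 1, run under the chiral zirconium binaphtholate made from Zr(OtBu)4 and the appropriate enantiomer of 3,3'-diiodo-BINOL, and TFA treatment then gives 6.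

3. Step 3.
- What may go wrong: attack of the sulfenyl chloride on the deactivated enol ether may be sluggish. Sulfenylation of the anisyl rings may compete. The chloride adduct may persist without elimination.
- Fallback (sets out from 6, comes back at 7): sulfur is introduced by cross-coupling instead of electrophilic substitution. NBS (CH2Cl2, 0 °C, dark) gives (2S,2'S,3R,3'R)-5,5'-dibromo-2,2'-bis(4-methoxyphenyl)-2,2',3,3'-tetrahydro-4H,4'H-[3,3'-bipyran]-4,4'-dione F8. Migita-type C–S cross-coupling with Bu3SnSPh under Pd(PPh3)4 in toluene at 90 °C, a neutral medium without free thiolate, then gives 7.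

Further compounds
F1 | step 7 | 1-[2-methoxy-4,6-bis(methoxymethoxy)phenyl]ethanone | CC(=O)c1c(OC)cc(OCOC)cc1OCOC
F2 | step 7 | 1,4-bis[2-methoxy-4,6-bis(methoxymethoxy)phenyl]butane-1,4-dione | COCOc1cc(OC)c(C(=O)CCC(=O)c2c(OC)cc(OCOC)cc2OCOC)c(OCOC)c1
F3 | step 7 | (2E,3E)-2,3-bis(4-methoxybenzylidene)-1,4-bis[2-methoxy-4,6-bis(methoxymethoxy)phenyl]butane-1,4-dione | COc1ccc(/C=C(/C(=O)c2c(OC)cc(OCOC)cc2OCOC)\C(=C/c2ccc(OC)cc2)C(=O)c2c(OC)cc(OCOC)cc2OCOC)cc1
F4 | step 7 | racemic trans,trans-biflavanone (16 together with its mirror image; relative configuration shown) | COc1ccc([C@H]2Oc3cc(O)cc(OC)c3C(=O)[C@@H]2[C@H]2C(=O)c3c(OC)cc(O)cc3O[C@@H]2c2ccc(OC)cc2)cc1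
F5 | step 2 | 1,8-bis(trimethylsilyl)octa-1,7-diyne-3,6-dione | C[Si](C)(C)C#CC(=O)CCC(=O)C#C[Si](C)(C)C
F6 | step 2 | (1E,7E)-1,8-dimethoxyocta-1,7-diene-3,6-dione | CO/C=C/C(=O)CCC(=O)/C=C/OC
F7 | step 2 | (1E,3Z,5Z,7E)-3,6-bis(tert-butyldimethylsilyloxy)-1,8-dimethoxyocta-1,3,5,7-tetraene | CO/C=C/C(O[Si](C)(C)C(C)(C)C)=C/C=C(O[Si](C)(C)C(C)(C)C)/C=C/OC
F8 | step 3 | (2S,2'S,3R,3'R)-5,5'-dibromo-2,2'-bis(4-methoxyphenyl)-2,2',3,3'-tetrahydro-4H,4'H-[3,3'-bipyran]-4,4'-dione | COc1ccc([C@H]2OC=C(Br)C(=O)[C@@H]2[C@H]2C(=O)C(Br)=CO[C@@H]2c2ccc(OC)cc2)cc1
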